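Watch the first product.

| flask | substrate | reagent | capture agent | time | remark |
|---|---|---|---|---|---|
| oak | 0.20 M (fed, over 12 s) | 2.00 equiv | 0.0600 M | 15 s | all else is in the flask from the start; the feed brings no volume worth counting |
| larch | 0.20 M | 2.00 equiv (fed, over 12 s) | 0.0600 M | 15 s | all else is in the flask from the start; the feed brings no volume worth counting |
| ash | 0.20 M | 2.00 equiv | 0.0600 M | 15 s | everything together at the start |

    substrate + reagent → first product (k1 = 0.21 M⁻¹ s⁻¹)
    reagent + triple product → tetra adduct (k2 = 0.48 M⁻¹ s⁻¹)
    first product + capture agent → trapped intermediate (k3 = 1.5 M⁻¹ s⁻¹)
    reagent + first product → double product (k4 = 0.28 M⁻¹ s⁻¹)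
    reagent + double product → triple product (k5 = 0.089 M⁻¹ s⁻¹)

- which flask leads in amount of trapped intermediate, in percent of the substrate charged ("all alike" within 1.5 percentage points) (oak / larch / ash / all alike)
- how much trapped intermediate is there at the end, in percent of the substrate charged: oak
- how much trapped intermediate is there at the end, in percent of the substrate charged: larch
- how much trapped intermediate is there at the end, in percent of the substrate charged: ash

The first product leaves by two doors, so take the pull of each at the charged concentrations. With [reagent] at 0.400 M, the capture agent pulls at 0.0900 s⁻¹ and the reagent at 0.112 s⁻¹. The capture share, a selectivity, is the capture pull over the sum of both pulls, 44.6 %, and you multiply it by the throughput, meaning what has left the substrate and also left the first product.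

In ash no first product stands at the start, so the trapped curve starts flat. Substrate lives 11.9 s and first product 4.95 s, so with both pulls held the first product peaks near 7.44 s. Its level at 15 s is 16.8 % and the substrate left is 28.4 %, which gives a throughput of 54.9 % and trapped intermediate of 24.5 %, under the 30.0 % that the capture charge allows.

A feed in oak or larch costs the clock half its length, leaving 9.00 s, and the same reckoning then gives oak 13.9 %. In larch, with [reagent] half-way up, the share reads 61.6 %, higher than at the full charge, so I put larch above oak and commit to ash ahead.

The forecast also names ash, but with a lower 17 % for ash than mine, and it sets oak and larch level at 11.5 % and 11.5 %, since “larch's milder reagent competition roughly offsets oak's fresher capture agent”.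

The simulation gives ash ahead, with 17.1 %, against 12.0 % for larch and 10.8 % for oak. In ash at 15.0 s substrate stood at 39.0 %, more than I reckoned, and first product at 21.2 %, so the throughput was 39.8 % and the share from the charge makes that 17.8 %. A neighbour of oak with 8.00 equiv of reagent has a capture share of 16.7 % and a throughput of 74.6 %, which gives 12.5 %, and its flask holds 11.6 %.

The constants are those of an exercise; no experiment stands behind them.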